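**Retrosynthetic overview**

1. Locants (3,7-dioxabicyclo[3.3.0]octane): C1 carbinol bridgehead, C2 (endo aryl), O3, C4, C5 (H bridgehead), C6 (exo aryl), O7, C8; ring A = C1-C2-O3-C4-C5, ring B = C1-C5-C6-O7-C8.
2. Last disconnection (ring A ether): the C2 aryl and C2-H come from aryllithium addition to a C2 lactone carbonyl and silane reduction of the lactol; hydride enters on the convex face, so the C2 aryl ends endo.
3. Key disconnection: the C6-aryl bond and the O7-C6 bond of ring B are made in one operation, joining veratrole to a monocyclic, aryl-free lactone diol dimethyl acetal by an acid-triggered acetal cyclisation / Friedel-Crafts arylation cascade.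
4. Enabling feature: C6 is an acetal-level carbon bound to O7 in a cis-fused bicycle, its oxocarbenium ion is open only on the convex face, and the target carries the C6 aryl exo (cis to H5), which is what arene attack on that face gives.
5. Ring order: ring A first as a lactone (C5 set by enamine catalysis, C1 by dihydroxylation anti to the C5 substituent), ring B in the key step, ring A converted from lactone to ether at the end.

Key step: step 4

Remark on the chemistry: the acid promoters (TsOH, CF3SO3H, BF3·OEt2) are taken as not consumed by the net equations, and the lactol of step 5 is written in its closed form although it equilibrates with the open hydroxy ketone.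

**Step 1**
Reactants: 1 methyl 4-oxobutanoate
Product: 3 (S)-4-(dimethoxymethyl)dihydrofuran-2(3H)-one, via hydroxy aldehyde 2 (not isolated)
Conditions: 37% aq. CH2O (3 equiv), (R)-α,α-diphenylprolinol trimethylsilyl ether (10 mol %), pH 7 buffer (NaH2PO4/Na2HPO4), toluene, rt; then HC(OMe)3 (3 equiv), TsOH·H2O (5 mol %), CH2Cl2, 0 °C to rt; then toluene, 50 °C
Reagents that add atoms: formaldehyde (C=O); trimethyl orthoformate (COC(OC)OC)
Why: Enamine-catalysed asymmetric α-hydroxymethylation (cross-aldol with formaldehyde) should set the stereocentre as (S), because the diphenyl(silyloxy)methyl group of the (R)-catalyst shields one face of the E-enamine of 1 and formaldehyde adds to the other; the labile α-branched aldehyde 2 is then locked at once as its dimethyl acetal while the γ-hydroxy ester lactonises.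

**Step 2**
Reactants: 3 (S)-4-(dimethoxymethyl)dihydrofuran-2(3H)-one
Product: 6 (S)-4-(dimethoxymethyl)-3-methylenedihydrofuran-2(3H)-one, via Mannich base 4 (not isolated), via methiodide 5 (not isolated)
Conditions: LiN(SiMe3)2 (1.1 equiv), THF, −78 °C, then Me2N=CH2+ I− (1.3 equiv), −78 °C to rt; MeI (5 equiv), MeOH, rt; NaHCO3, CH2Cl2/H2O, rt
Reagents that add atoms: dimethyl(methylidene)ammonium iodide (C=[N+](C)C.[I-])
Why: Mannich aminomethylation of the lactone enolate, N-methylation and Hofmann-type elimination is the standard α-methylenation of γ-butyrolactones; C4 is untouched, the C3 centre of 4 is lost again, and the mild bicarbonate base should avoid migration of the exocyclic double bond into the ring.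

**Step 3**
Reactants: 6 (S)-4-(dimethoxymethyl)-3-methylenedihydrofuran-2(3H)-one
Product: 7 (3R,4R)-4-(dimethoxymethyl)-3-hydroxy-3-(hydroxymethyl)dihydrofuran-2(3H)-one
Conditions: OsO4 (2 mol %), N-methylmorpholine N-oxide (1.5 equiv), acetone/H2O (5:1), 0 °C to rt
Reagents that add atoms: N-methylmorpholine N-oxide (C[N+]1([O-])CCOCC1); water (O)
Why: Osmium-catalysed syn-dihydroxylation should occur on the alkene face anti to the C4 dimethoxymethyl group, so the new tertiary hydroxyl at C3 is trans and the hydroxymethyl group cis to the acetal carbon (3R), the only arrangement that can close the cis-fused ring B.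

**Step 4**
Reactants: 7 (3R,4R)-4-(dimethoxymethyl)-3-hydroxy-3-(hydroxymethyl)dihydrofuran-2(3H)-one; 8 veratrole (1,2-dimethoxybenzene)
Product: 10 (1R,5S,6R)-6-(3,4-dimethoxyphenyl)-1-hydroxy-3,7-dioxabicyclo[3.3.0]octan-2-one, via bicyclic methyl acetal 9 (not isolated)
Conditions: 8 (3 equiv), CF3SO3H (10 mol %), CH2Cl2/(CF3)2CHOH (4:1), −20 to 0 °C
Reagents that add atoms: none
Why: Triflic acid should ionise the dimethyl acetal of 7 to a methoxycarbenium ion that the primary hydroxyl captures in a 5-exo-trig closure, giving ring B as methyl acetal 9; a second ionisation gives the cis-fused bicyclic oxocarbenium ion at C6, which veratrole attacks through its C4 position (para to a methoxy group) in a Friedel-Crafts alkylation, followed by rearomatisation. The closest known reaction type is the acid-mediated C-arylation of 2-alkoxytetrahydrofurans and glycosyl donors by electron-rich arenes (Friedel-Crafts C-glycosylation). The new stereocentre C6 is controlled by the bicyclo[3.3.0] framework: the arene approaches the convex face, syn to H5 and the C1 hydroxyl, so the aryl group ends exo (6R); the exo isomer is also the thermodynamic one, so any reversible ionisation of the product ether corrects in the same direction, and C5 cannot scramble because only the cis ring fusion is viable. The step needs ring closure before intermolecular arylation (secured by the fast intramolecular five-membered capture), para regioselectivity on the arene (secured by the two methoxy groups) and mono-arylation without ring opening (secured by the much lower ionisability of the product ether compared with the acetal at this temperature). The lactone and the tertiary alcohol are inert here, and hexafluoroisopropanol stabilises the cation and raises the rate with the moderately nucleophilic arene.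

**Step 5**
Reactants: 10 (1R,5S,6R)-6-(3,4-dimethoxyphenyl)-1-hydroxy-3,7-dioxabicyclo[3.3.0]octan-2-one; 11 4-bromo-1,2-dimethoxybenzene
Product: 13 (1R,5S,6R)-2,6-bis(3,4-dimethoxyphenyl)-3,7-dioxabicyclo[3.3.0]octane-1,2-diol (C2 epimers), via aryllithium 12 (not isolated)
Conditions: 11 (2.4 equiv), n-BuLi (2.3 equiv), THF, −78 °C; then 10, −78 °C; H2O
Reagents that add atoms: none
Why: Bromine-lithium exchange gives 12, whose first equivalent deprotonates the tertiary hydroxyl and whose second adds to the lactone carbonyl (1,2-addition of an aryllithium to a lactone, as in C-aryl glycoside synthesis); C1 bears no hydrogen, so enolisation cannot compete, the tetrahedral adduct should survive at −78 °C, and the C2 centre formed here is removed in step 6.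

**Step 6**
Reactants: 13 (1R,5S,6R)-2,6-bis(3,4-dimethoxyphenyl)-3,7-dioxabicyclo[3.3.0]octane-1,2-diol
Product: 14 (1R,2R,5S,6R)-2,6-bis(3,4-dimethoxyphenyl)-3,7-dioxabicyclo[3.3.0]octan-1-ol
Conditions: Et3SiH (3 equiv), BF3·OEt2 (2 equiv), CH2Cl2, −78 to −40 °C; sat. aq NaHCO3
Reagents that add atoms: none
Why: Lewis acid-promoted ionic hydrogenation of a lactol: BF3·OEt2 ionises 13 to the aryl-stabilised oxocarbenium ion at C2 and Et3SiH should deliver hydride to the convex face of the cis-fused bicycle, so H2 ends exo (cis to the C1 hydroxyl) and the aryl group endo (2R), the kinetic product being kept by the low temperature.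

**Compound list**

1 | methyl 4-oxobutanoate | COC(=O)CCC=O | starting material
2 | methyl (S)-3-formyl-4-hydroxybutanoate | OC[C@@H](C=O)CC(=O)OC | intermediate
3 | (S)-4-(dimethoxymethyl)dihydrofuran-2(3H)-one | O=C1OC[C@@H](C(OC)OC)C1 | intermediate
4 | (3R,4S)-4-(dimethoxymethyl)-3-[(dimethylamino)methyl]dihydrofuran-2(3H)-one | O=C1OC[C@@H](C(OC)OC)[C@@H]1CN(C)C | intermediate
5 | [(3R,4S)-4-(dimethoxymethyl)-2-oxotetrahydrofuran-3-yl]-N,N,N-trimethylmethanaminium iodide | O=C1OC[C@@H](C(OC)OC)[C@@H]1C[N+](C)(C)C.[I-] | intermediate
6 | (S)-4-(dimethoxymethyl)-3-methylenedihydrofuran-2(3H)-one | O=C1OC[C@@H](C(OC)OC)C1=C | intermediate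
7 | (3R,4R)-4-(dimethoxymethyl)-3-hydroxy-3-(hydroxymethyl)dihydrofuran-2(3H)-one | O=C1OC[C@@H](C(OC)OC)[C@@]1(O)CO | intermediate
8 | veratrole (1,2-dimethoxybenzene) | COc1ccccc1OC | starting material
9 | (1R,5R)-1-hydroxy-6-methoxy-3,7-dioxabicyclo[3.3.0]octan-2-one (C6 epimers; same spatial arrangement at C5 as in 10) | O=C1OC[C@H]2C(OC)OC[C@@]12O | intermediate
10 | (1R,5S,6R)-6-(3,4-dimethoxyphenyl)-1-hydroxy-3,7-dioxabicyclo[3.3.0]octan-2-one | O=C1OC[C@H]2[C@H](c3ccc(OC)c(OC)c3)OC[C@@]12O | intermediate
11 | 4-bromo-1,2-dimethoxybenzene | COc1ccc(Br)cc1OC | starting material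
12 | (3,4-dimethoxyphenyl)lithium | [Li]c1ccc(OC)c(OC)c1 | intermediate
13 | (1R,5S,6R)-2,6-bis(3,4-dimethoxyphenyl)-3,7-dioxabicyclo[3.3.0]octane-1,2-diol (C2 epimers) | COc1ccc(C2(O)OC[C@H]3[C@H](c4ccc(OC)c(OC)c4)OC[C@@]23O)cc1OC | intermediate
14 | (1R,2R,5S,6R)-2,6-bis(3,4-dimethoxyphenyl)-3,7-dioxabicyclo[3.3.0]octan-1-ol (CNP0422369.4) | COc1ccc([C@H]2OC[C@H]3[C@H](c4ccc(OC)c(OC)c4)OC[C@@]23O)cc1OC | target

**Step count and risks**

Total step count: 6. Longest linear sequence: 6 steps (1 to 14).

Steps most likely to fail:

Step 4. The arylation may stall because veratrole is only a moderate π-nucleophile, or it may overrun by ionisation of the product ether and a second arylation with ring opening. The fallback sets out from 7 and forms the same C6-aryl bond by organometallic 1,2-addition instead of electrophilic aromatic substitution. Aqueous acid (CF3CO2H/H2O, rt) should hydrolyse the acetal of 7 to the lactol (1R,5R)-1,6-dihydroxy-3,7-dioxabicyclo[3.3.0]octan-2-one F1. (3,4-Dimethoxyphenyl)titanium triisopropoxide, made from (3,4-dimethoxyphenyl)magnesium bromide and ClTi(OCHMe2)3 in THF at −40 °C and selective for the aldehyde tautomer over the lactone, should then give the diol (3R,4S)-4-[(3,4-dimethoxyphenyl)(hydroxy)methyl]-3-hydroxy-3-(hydroxymethyl)dihydrofuran-2(3H)-one F2 as a mixture of carbinol epimers. Catalytic camphorsulfonic acid in CH2Cl2 should cyclise F2 through the 3,4-dimethoxybenzyl cation to the exo aryl ether, and the route is rejoined at 10.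

Step 6. Hydride delivery next to the C1 hydroxyl may show poor facial selectivity, or the acid may epimerise the endo aryl ether at C2 to the exo isomer. The fallback sets out from 13 and sets C2 by chelation-controlled ketone reduction followed by a stereoretentive ring closure. Zn(BH4)2 in Et2O at −20 °C should reduce the open hydroxy ketone form through a zinc chelate of the ketone and the C1 hydroxyl, attacked from the less hindered C8 methylene side, to give (3R,4S,5R)-5-(3,4-dimethoxyphenyl)-3-[(R)-(3,4-dimethoxyphenyl)(hydroxy)methyl]-4-(hydroxymethyl)tetrahydrofuran-3-ol F3. Selective sulfonylation of the primary hydroxyl (TsCl, pyridine, 0 °C) should give [(2R,3S,4R)-2-(3,4-dimethoxyphenyl)-4-[(R)-(3,4-dimethoxyphenyl)(hydroxy)methyl]-4-hydroxytetrahydrofuran-3-yl]methyl 4-methylbenzenesulfonate F4. NaH in THF at 0 °C should then close ring A by attack of the benzylic oxygen on the primary carbon, which leaves the C2 configuration untouched, and the route ends at 14.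

Step 1. Enantiopurity may erode by enolisation of aldehyde 2, and material may be lost by dehydration to the α-methylene aldehyde, before the acetal is in place. The fallback sets out from 1 and creates the stereocentre only after the aldehyde is masked. Amine-catalysed Mannich condensation with formaldehyde (37% aq. CH2O, pyrrolidine and propionic acid, 10 mol % each, i-PrOH, 45 °C) should give methyl 3-formylbut-3-enoate F5, and HC(OMe)3 with catalytic TsOH its acetal methyl 3-(dimethoxymethyl)but-3-enoate F6. Ester-directed rhodium-catalysed asymmetric hydroboration with pinacolborane (bis(norbornadiene)rhodium tetrafluoroborate, Rh(C7H8)2BF4, with a chiral monodentate phosphite ligand, THF, rt) should give methyl (R)-3-(dimethoxymethyl)-4-(4,4,5,5-tetramethyl-1,3,2-dioxaborolan-2-yl)butanoate F7. Oxidation with NaBO3·4H2O in THF/H2O should give methyl (S)-3-(dimethoxymethyl)-4-hydroxybutanoate F8, which lactonises with catalytic TsOH in toluene, and the route is rejoined at 3.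

**Further compounds**

F1 | step 4 | (1R,5R)-1,6-dihydroxy-3,7-dioxabicyclo[3.3.0]octan-2-one (C6 epimers) | O=C1OC[C@H]2C(O)OC[C@@]12O
F2 | step 4 | (3R,4S)-4-[(3,4-dimethoxyphenyl)(hydroxy)methyl]-3-hydroxy-3-(hydroxymethyl)dihydrofuran-2(3H)-one (carbinol epimers) | O=C1OC[C@@H](C(O)c2ccc(OC)c(OC)c2)[C@@]1(O)CO
F3 | step 6 | (3R,4S,5R)-5-(3,4-dimethoxyphenyl)-3-[(R)-(3,4-dimethoxyphenyl)(hydroxy)methyl]-4-(hydroxymethyl)tetrahydrofuran-3-ol | COc1ccc([C@@H](O)[C@]2(O)CO[C@@H](c3ccc(OC)c(OC)c3)[C@@H]2CO)cc1OC
F4 | step 6 | [(2R,3S,4R)-2-(3,4-dimethoxyphenyl)-4-[(R)-(3,4-dimethoxyphenyl)(hydroxy)methyl]-4-hydroxytetrahydrofuran-3-yl]methyl 4-methylbenzenesulfonate | COc1ccc([C@@H](O)[C@]2(O)CO[C@@H](c3ccc(OC)c(OC)c3)[C@@H]2COS(=O)(=O)c4ccc(C)cc4)cc1OC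
F5 | step 1 | methyl 3-formylbut-3-enoate | COC(=O)CC(=C)C=O
F6 | step 1 | methyl 3-(dimethoxymethyl)but-3-enoate | COC(=O)CC(=C)C(OC)OC
F7 | step 1 | methyl (R)-3-(dimethoxymethyl)-4-(4,4,5,5-tetramethyl-1,3,2-dioxaborolan-2-yl)butanoate | CC1(C)OB(C[C@@H](C(OC)OC)CC(=O)OC)OC1(C)C
F8 | step 1 | methyl (S)-3-(dimethoxymethyl)-4-hydroxybutanoate | OC[C@@H](C(OC)OC)CC(=O)OC
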